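1. Last bond made is C15–Br, by radical Markovnikov hydrobromination (metal-hydride H-atom transfer) of a 14-isopropenyl macrolactone. The 15-membered lactone is closed just before by Pd-catalysed carbonylation of an aryl bromide onto the C14 hydroxyl, so the benzoate carbon comes from CO.
2. Key disconnection C9–C10: an iron-catalysed radical decarboxylative alkenylation joins the cyclohexene acid (C9 radical from its redox-active ester) to an (E)-alkenylzinc carrying C10–C15. ent-Shi epoxidation and bromide SN2 opening then set C10 and C11.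
3. The cyclohexene (C2, C6, C7) comes from a bromonium-relay cation–olefin cyclisation of an enantiopure bromo-γ-lactone (Shi epoxide, then bromide). The lactone is the nucleofuge, and the acid it releases is the radical precursor of line 2.
4. Both halves are cut from one building block, (3S,6E)-7-iodo-2,6-dimethylhepta-1,6-dien-3-ol (pent-4-ynal + 2-bromopropene + Me3Al): Johnson–Claisen for C2–C9, silyl ether for C10–C15. The arene is o-cresol.
5. Ring order: arene (bought), then cyclohexene (step 10), then macrolactone (step 15).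

Assumption: locants C1–C15 are those of the diterpene chain (C1 benzylic CH2; C2–C7 ring; C8–C15 chain with Br at C10, OH/Me at C11, O at C14, CMe2Br at C15); pent-4-ynal and both antipodes of the Shi ketone are taken as purchasable.

Step 1
Reactants: 1 2-methylphenol (o-cresol)
Product: 2 4-bromo-2-methylphenol
Conditions: Br2 (1.0 equiv), CH2Cl2, 0 °C
Reagents that add atoms: bromine (BrBr)
Why: Electrophilic aromatic bromination occurs para to the hydroxyl group, the most activated and least hindered position of o-cresol.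

Step 2
Reactants: 2 4-bromo-2-methylphenol
Product: 3 4-bromo-2-methylphenyl pivalate
Conditions: PivCl, Et3N, DMAP (cat.), CH2Cl2, 0 °C to rt
Reagents that add atoms: pivaloyl chloride (CC(C)(C)C(Cl)=O)
Why: Standard O-acylation; the hindered, electron-withdrawing pivalate makes the phenol oxygen non-nucleophilic for the later cationic, oxidative and carbonylative steps.

Step 3
Reactants: 3 4-bromo-2-methylphenyl pivalate
Product: 4 4-bromo-2-(bromomethyl)phenyl pivalate
Conditions: NBS, AIBN (cat.), PhCF3, 80 °C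
Reagents that add atoms: N-bromosuccinimide (O=C1CCC(=O)N1Br)
Why: Wohl–Ziegler radical bromination takes place at the only benzylic C–H position.

Step 4
Reactants: 5 pent-4-ynal; 6 2-bromopropene
Product: 8 (3S)-2-methylhept-1-en-6-yn-3-ol, via trimethylsilyl ether 7 (not isolated)
Conditions: CrCl2 (10 mol %), NiCl2 (2 mol %), chiral oxazoline–sulfonamide ligand (antipode giving the S alcohol, 12 mol %), Mn, Me3SiCl, Et3N, LiCl, MeCN, rt; then 1 M HCl, THF
Reagents that add atoms: none
Why: Catalytic asymmetric Nozaki–Hiyama–Kishi alkenylation in which nickel passes the isopropenyl group to chromium and the chromium-bound chiral ligand differentiates the aldehyde faces, setting the carbinol that becomes C14 in one half and is erased in the other.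

Step 5
Reactants: 8 (3S)-2-methylhept-1-en-6-yn-3-ol
Product: 10 (3S,6E)-7-iodo-2,6-dimethylhepta-1,6-dien-3-ol, via alkenyldimethylalane 9 (not isolated)
Conditions: Me3Al (3 equiv), Cp2ZrCl2 (25 mol %), CH2Cl2, 0 °C to rt; then I2, THF, −30 °C
Reagents that add atoms: trimethylaluminium (C[Al](C)C); iodine ([I][I])
Why: Zirconium-catalysed Negishi carboalumination adds methyl and aluminium syn across the terminal alkyne with methyl on the internal carbon, and iodinolysis with retention gives only the E iodoalkene; the stereocentre is not touched.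

Step 6
Reactants: 10 (3S,6E)-7-iodo-2,6-dimethylhepta-1,6-dien-3-ol
Product: 12 methyl (4E,8E)-9-iodo-4,8-dimethylnona-4,8-dienoate, via mixed ketene acetal 11 (not isolated)
Conditions: MeC(OMe)3 (6 equiv), EtCO2H (cat.), toluene, 110 °C, MeOH distilled off
Reagents that add atoms: trimethyl orthoacetate (COC(C)(OC)OC)
Why: Johnson–Claisen rearrangement through a chair transition state with the chain equatorial gives the E trisubstituted C6=C7 alkene and adds C9 plus the ester carbon; the carbinol stereocentre is consumed.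

Step 7
Reactants: 12 methyl (4E,8E)-9-iodo-4,8-dimethylnona-4,8-dienoate
Product: 13 methyl 3-[(2R,3R)-3-[(3E)-4-iodo-3-methylbut-3-en-1-yl]-2-methyloxiran-2-yl]propanoate
Conditions: Shi ketone (D-fructose-derived, 30 mol %), KHSO5, K2CO3, Bu4NHSO4, MeCN–(MeO)2CH2–aq. borate buffer, 0 °C
Reagents that add atoms: potassium peroxymonosulfate ([K+].[O-]S(=O)(=O)OO)
Why: Shi asymmetric epoxidation, in which the chiral dioxirane attacks the electron-rich trisubstituted C6=C7 alkene through the spiro transition state to give the (6R,7R) epoxide while the electron-poor iodoalkene does not react.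

Step 8
Reactants: 13 methyl 3-[(2R,3R)-3-[(3E)-4-iodo-3-methylbut-3-en-1-yl]-2-methyloxiran-2-yl]propanoate; 4 4-bromo-2-(bromomethyl)phenyl pivalate
Product: 15 methyl 3-[(2R,3R)-3-{(3E)-5-[5-bromo-2-(pivaloyloxy)phenyl]-3-methylpent-3-en-1-yl}-2-methyloxiran-2-yl]propanoate, via benzylzinc bromide 14 (not isolated)
Conditions: 4, Zn dust, LiCl, THF, rt; then 13, Pd(PPh3)4 (5 mol %), THF, 40 °C
Reagents that add atoms: none
Why: Negishi cross-coupling in which zerovalent palladium inserts into the alkenyl C–I bond much faster than into the aryl C–Br bond and the benzylzinc couples with retention of the E geometry, leaving epoxide and esters untouched.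

Step 9
Reactants: 15 methyl 3-[(2R,3R)-3-{(3E)-5-[5-bromo-2-(pivaloyloxy)phenyl]-3-methylpent-3-en-1-yl}-2-methyloxiran-2-yl]propanoate
Product: 17 4-bromo-2-[(2E,6S)-6-bromo-3-methyl-6-[(2R)-2-methyl-5-oxooxolan-2-yl]hex-2-en-1-yl]phenyl pivalate, via bromohydrin methyl ester 16 (not isolated)
Conditions: Li2NiBr4 (2 equiv), THF, 0 °C to rt; then PPTS (cat.), toluene, 50 °C
Reagents that add atoms: dilithium tetrabromonickelate ([Li+].[Li+].Br[Ni-2](Br)(Br)Br)
Why: SN2 opening of the trisubstituted epoxide by bromide at the secondary carbon C6 with inversion (6R to 6S) leaves C7 (R) as a tertiary alcohol that lactonises onto the γ-ester, so Br and the lactone oxygen end up anti.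

Step 10
Reactants: 17 4-bromo-2-[(2E,6S)-6-bromo-3-methyl-6-[(2R)-2-methyl-5-oxooxolan-2-yl]hex-2-en-1-yl]phenyl pivalate
Product: 18 3-[(1S,2R,6S)-6-bromo-2-{[5-bromo-2-(pivaloyloxy)phenyl]methyl}-1,3-dimethylcyclohex-3-en-1-yl]propanoic acid
Conditions: SnCl4 (3 equiv), 2,6-di-tert-butyl-4-methylpyridine, CH2Cl2–MeNO2, −40 to 0 °C, high dilution; then 1 M HCl
Reagents that add atoms: none
Why: Proposed new method: SnCl4 bound to the lactone carbonyl turns the tertiary C7–O bond into a nucleofuge (alkyl–oxygen ionisation of a tertiary γ-lactone, as in Lewis-acid Friedel–Crafts alkylations with such lactones), the anti-periplanar C6–Br bond assists its departure to give the configurationally defined bromonium ion (closest known reaction type: enantiospecific polyene cyclisation started by ionising enantiopure β-bromo esters of bromohydrins), the E C2=C3 alkene attacks C7 anti to bromine through a chair so that C7 becomes S with Br, the C7 methyl and the benzyl group at C2 (R) all cis, loss of H-4 gives the endocyclic alkene, and the nucleofuge ends as the free acid.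

Step 11
Reactants: 10 (3S,6E)-7-iodo-2,6-dimethylhepta-1,6-dien-3-ol
Product: 19 triethyl{[(3S,6E)-7-iodo-2,6-dimethylhepta-1,6-dien-3-yl]oxy}silane
Conditions: Et3SiCl, imidazole, CH2Cl2, 0 °C
Reagents that add atoms: chlorotriethylsilane (CC[Si](Cl)(CC)CC)
Why: Silylation masks the future C14 hydroxyl so that it cannot later open the 10,11-epoxide to a tetrahydrofuran.

Step 12
Reactants: 18 3-[(1S,2R,6S)-6-bromo-2-{[5-bromo-2-(pivaloyloxy)phenyl]methyl}-1,3-dimethylcyclohex-3-en-1-yl]propanoic acid; 19 triethyl{[(3S,6E)-7-iodo-2,6-dimethylhepta-1,6-dien-3-yl]oxy}silane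
Product: 23 4-bromo-2-{[(1R,5S,6S)-5-bromo-6-[(3E,7S)-4,8-dimethyl-7-(triethylsilyloxy)nona-3,8-dien-1-yl]-2,6-dimethylcyclohex-2-en-1-yl]methyl}phenyl pivalate, via redox-active ester 20 (not isolated), via alkenyllithium 21 (not isolated), via alkenylzinc chloride 22 (not isolated)
Conditions: 18, N-hydroxytetrachlorophthalimide, DIC, DMAP (cat.), CH2Cl2, rt, urea filtered off; 19, t-BuLi (2 equiv), Et2O, −78 °C, then ZnCl2, THF; then Fe(acac)3 (20 mol %), dppBz (24 mol %), THF, rt
Reagents that add atoms: none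
Why: Radical decarboxylative alkenylation of a redox-active ester, in which electron transfer from the low-valent iron–alkenyl species to 20 expels CO2 and the imide anion to give the primary C9 radical, which recombines at iron and is reductively eliminated with the alkenyl group with retention of the E geometry, so the C9–C10 bond joins the two halves without touching a stereocentre; the ester is reduced far more easily than the hindered secondary C6–Br bond and iron does not insert into the aryl bromide.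

Step 13
Reactants: 23 4-bromo-2-{[(1R,5S,6S)-5-bromo-6-[(3E,7S)-4,8-dimethyl-7-(triethylsilyloxy)nona-3,8-dien-1-yl]-2,6-dimethylcyclohex-2-en-1-yl]methyl}phenyl pivalate
Product: 24 4-bromo-2-{[(1R,5S,6S)-5-bromo-2,6-dimethyl-6-(2-{(2S,3S)-3-methyl-3-[(3S)-4-methyl-3-(triethylsilyloxy)pent-4-en-1-yl]oxiran-2-yl}ethyl)cyclohex-2-en-1-yl]methyl}phenyl pivalate
Conditions: ent-Shi ketone (L-fructose-derived, 30 mol %), KHSO5 (1.3 equiv), K2CO3, Bu4NHSO4, MeCN–(MeO)2CH2–aq. borate buffer, −5 °C
Reagents that add atoms: potassium peroxymonosulfate ([K+].[O-]S(=O)(=O)OO)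
Why: Shi epoxidation with the enantiomeric ketone gives the (10S,11S) epoxide under reagent control, the unhindered acyclic trisubstituted alkene reacting ahead of the hindered ring alkene and of the 1,1-disubstituted isopropenyl group, which is a poor substrate for this catalyst.

Step 14
Reactants: 24 4-bromo-2-{[(1R,5S,6S)-5-bromo-2,6-dimethyl-6-(2-{(2S,3S)-3-methyl-3-[(3S)-4-methyl-3-(triethylsilyloxy)pent-4-en-1-yl]oxiran-2-yl}ethyl)cyclohex-2-en-1-yl]methyl}phenyl pivalate
Product: 26 4-bromo-2-{[(1R,5S,6S)-5-bromo-6-[(3R,4S,7S)-3-bromo-4,7-dihydroxy-4,8-dimethylnon-8-en-1-yl]-2,6-dimethylcyclohex-2-en-1-yl]methyl}phenyl pivalate, via bromohydrin silyl ether 25 (not isolated)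
Conditions: Li2NiBr4 (2 equiv), THF, 0 °C to rt; then HF·pyridine, THF, 0 °C
Reagents that add atoms: dilithium tetrabromonickelate ([Li+].[Li+].Br[Ni-2](Br)(Br)Br)
Why: SN2 opening at the secondary carbon C10 with inversion gives the (10R) bromide and the (11S) tertiary alcohol (anti bromohydrin), and the silyl ether is removed only afterwards, so the free C14 hydroxyl never meets the epoxide.

Step 15
Reactants: 26 4-bromo-2-{[(1R,5S,6S)-5-bromo-6-[(3R,4S,7S)-3-bromo-4,7-dihydroxy-4,8-dimethylnon-8-en-1-yl]-2,6-dimethylcyclohex-2-en-1-yl]methyl}phenyl pivalate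
Product: 27 (2R,6S,7S,10R,11S,14S)-14-isopropenyl macrolactone O-pivalate (target skeleton with C(CH3)=CH2 at C14 in place of CMe2Br; phenol as pivalate)
Conditions: Pd(OAc)2 (10 mol %), Xantphos (12 mol %), CO (1 atm), Et3N (3 equiv), toluene, 80 °C, syringe-pump addition to 2 mM
Reagents that add atoms: carbon monoxide ([C-]#[O+])
Why: Carbonylative macrolactonisation (alkoxycarbonylation of an aryl bromide), in which zerovalent palladium inserts into the aryl C–Br bond, CO insertion gives the acylpalladium, and the secondary allylic C14 hydroxyl closes the 15-membered lactone with retention at C14 while the tertiary C11 hydroxyl is too hindered to compete.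

Step 16
Reactants: 27 (2R,6S,7S,10R,11S,14S)-14-isopropenyl macrolactone O-pivalate
Product: 28 (2R,6S,7S,10R,11S,14S)-14-isopropenyl macrolactone phenol (15-debromo-15(16)-ene analogue of the target)
Conditions: N2H4·H2O (5 equiv), THF, 0 °C to rt
Reagents that add atoms: none
Why: Chemoselective hydrazinolysis of the activated aryl ester, which leaves the benzoate-type macrolactone of a secondary alcohol, the bromohydrin and the alkyl bromides alone.

Step 17
Reactants: 28 (2R,6S,7S,10R,11S,14S)-14-isopropenyl macrolactone phenol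
Product: 29 CNP0215732.1 (target; (2R,6S,7S,10R,11S,14S)-6,10-dibromo-14-(2-bromopropan-2-yl)-11-hydroxy macrolactone)
Conditions: Co(acac)2 (30 mol %), t-BuOOH (30 mol %), Et3SiH (3 equiv), TsBr (2.5 equiv), n-PrOH–CH2Cl2, rt
Reagents that add atoms: 4-methylbenzenesulfonyl bromide (Cc1ccc(cc1)S(=O)(=O)Br)
Why: Radical Markovnikov hydrobromination by metal-hydride hydrogen atom transfer, in which the cobalt hydride gives a hydrogen atom to the terminal CH2 of the 1,1-disubstituted isopropenyl group (faster than to the hindered trisubstituted ring alkene) and the tertiary C15 radical takes bromine from TsBr; C15 is not a stereocentre and C14 is untouched.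

Compound list
1 | 2-methylphenol (o-cresol) | Cc1ccccc1O | starting material
2 | 4-bromo-2-methylphenol | Cc1cc(Br)ccc1O | intermediate
3 | 4-bromo-2-methylphenyl pivalate | Cc1cc(Br)ccc1OC(=O)C(C)(C)C | intermediate
4 | 4-bromo-2-(bromomethyl)phenyl pivalate | BrCc1cc(Br)ccc1OC(=O)C(C)(C)C | intermediate
5 | pent-4-ynal | C#CCCC=O | starting material
6 | 2-bromopropene | CC(Br)=C | starting material
7 | trimethyl{[(3S)-2-methylhept-1-en-6-yn-3-yl]oxy}silane | C#CCC[C@H](O[Si](C)(C)C)C(C)=C | intermediate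
8 | (3S)-2-methylhept-1-en-6-yn-3-ol | C#CCC[C@H](O)C(C)=C | intermediate
9 | [(1E,5S)-5-(dimethylalumanyloxy)-2,6-dimethylhepta-1,6-dien-1-yl]dimethylalane | C[Al](C)/C=C(C)/CC[C@H](O[Al](C)C)C(C)=C | intermediate
10 | (3S,6E)-7-iodo-2,6-dimethylhepta-1,6-dien-3-ol | I/C=C(C)/CC[C@H](O)C(C)=C | intermediate
11 | (3S,6E)-7-iodo-3-[(1-methoxyethenyl)oxy]-2,6-dimethylhepta-1,6-diene | I/C=C(C)/CC[C@H](OC(=C)OC)C(C)=C | intermediate
12 | methyl (4E,8E)-9-iodo-4,8-dimethylnona-4,8-dienoate | COC(=O)CC/C(C)=C/CC/C(C)=C/I | intermediate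
13 | methyl 3-[(2R,3R)-3-[(3E)-4-iodo-3-methylbut-3-en-1-yl]-2-methyloxiran-2-yl]propanoate | COC(=O)CC[C@@]1(C)O[C@@H]1CC/C(C)=C/I | intermediate
14 | {[5-bromo-2-(pivaloyloxy)phenyl]methyl}zinc bromide | Br[Zn]Cc1cc(Br)ccc1OC(=O)C(C)(C)C | intermediate
15 | methyl 3-[(2R,3R)-3-{(3E)-5-[5-bromo-2-(pivaloyloxy)phenyl]-3-methylpent-3-en-1-yl}-2-methyloxiran-2-yl]propanoate | COC(=O)CC[C@@]1(C)O[C@@H]1CC/C(C)=C/Cc2cc(Br)ccc2OC(=O)C(C)(C)C | intermediate
16 | methyl (4R,5S,8E)-5-bromo-10-[5-bromo-2-(pivaloyloxy)phenyl]-4-hydroxy-4,8-dimethyldec-8-enoate | COC(=O)CC[C@@](C)(O)[C@@H](Br)CC/C(C)=C/Cc1cc(Br)ccc1OC(=O)C(C)(C)C | intermediate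
17 | 4-bromo-2-[(2E,6S)-6-bromo-3-methyl-6-[(2R)-2-methyl-5-oxooxolan-2-yl]hex-2-en-1-yl]phenyl pivalate | O=C1CC[C@@](C)(O1)[C@@H](Br)CC/C(C)=C/Cc2cc(Br)ccc2OC(=O)C(C)(C)C | intermediate
18 | 3-[(1S,2R,6S)-6-bromo-2-{[5-bromo-2-(pivaloyloxy)phenyl]methyl}-1,3-dimethylcyclohex-3-en-1-yl]propanoic acid | CC1=CC[C@H](Br)[C@@](C)(CCC(=O)O)[C@@H]1Cc2cc(Br)ccc2OC(=O)C(C)(C)C | intermediate
19 | triethyl{[(3S,6E)-7-iodo-2,6-dimethylhepta-1,6-dien-3-yl]oxy}silane | I/C=C(C)/CC[C@H](O[Si](CC)(CC)CC)C(C)=C | intermediate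
20 | 4,5,6,7-tetrachloro-1,3-dioxoisoindolin-2-yl ester of acid 18 | CC1=CC[C@H](Br)[C@@](C)(CCC(=O)ON3C(=O)c4c(Cl)c(Cl)c(Cl)c(Cl)c4C3=O)[C@@H]1Cc2cc(Br)ccc2OC(=O)C(C)(C)C | intermediate
21 | [(1E,5S)-2,6-dimethyl-5-(triethylsilyloxy)hepta-1,6-dien-1-yl]lithium | [Li]/C=C(C)/CC[C@H](O[Si](CC)(CC)CC)C(C)=C | intermediate
22 | [(1E,5S)-2,6-dimethyl-5-(triethylsilyloxy)hepta-1,6-dien-1-yl]zinc chloride | Cl[Zn]/C=C(C)/CC[C@H](O[Si](CC)(CC)CC)C(C)=C | intermediate
23 | 4-bromo-2-{[(1R,5S,6S)-5-bromo-6-[(3E,7S)-4,8-dimethyl-7-(triethylsilyloxy)nona-3,8-dien-1-yl]-2,6-dimethylcyclohex-2-en-1-yl]methyl}phenyl pivalate | CC1=CC[C@H](Br)[C@@](C)(CC/C=C(C)/CC[C@H](O[Si](CC)(CC)CC)C(C)=C)[C@@H]1Cc2cc(Br)ccc2OC(=O)C(C)(C)C | intermediate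
24 | 4-bromo-2-{[(1R,5S,6S)-5-bromo-2,6-dimethyl-6-(2-{(2S,3S)-3-methyl-3-[(3S)-4-methyl-3-(triethylsilyloxy)pent-4-en-1-yl]oxiran-2-yl}ethyl)cyclohex-2-en-1-yl]methyl}phenyl pivalate | CC1=CC[C@H](Br)[C@@](C)(CC[C@@H]3O[C@@]3(C)CC[C@H](O[Si](CC)(CC)CC)C(C)=C)[C@@H]1Cc2cc(Br)ccc2OC(=O)C(C)(C)C | intermediate
25 | 4-bromo-2-{[(1R,5S,6S)-5-bromo-6-[(3R,4S,7S)-3-bromo-4-hydroxy-4,8-dimethyl-7-(triethylsilyloxy)non-8-en-1-yl]-2,6-dimethylcyclohex-2-en-1-yl]methyl}phenyl pivalate | CC1=CC[C@H](Br)[C@@](C)(CC[C@@H](Br)[C@@](C)(O)CC[C@H](O[Si](CC)(CC)CC)C(C)=C)[C@@H]1Cc2cc(Br)ccc2OC(=O)C(C)(C)C | intermediate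
26 | 4-bromo-2-{[(1R,5S,6S)-5-bromo-6-[(3R,4S,7S)-3-bromo-4,7-dihydroxy-4,8-dimethylnon-8-en-1-yl]-2,6-dimethylcyclohex-2-en-1-yl]methyl}phenyl pivalate | CC1=CC[C@H](Br)[C@@](C)(CC[C@@H](Br)[C@@](C)(O)CC[C@H](O)C(C)=C)[C@@H]1Cc2cc(Br)ccc2OC(=O)C(C)(C)C | intermediate
27 | (2R,6S,7S,10R,11S,14S)-14-isopropenyl macrolactone O-pivalate | CC1=CC[C@H](Br)[C@@]2(C)CC[C@@H](Br)[C@@](C)(O)CC[C@@H](C(C)=C)OC(=O)c3ccc(OC(=O)C(C)(C)C)c(c3)C[C@H]12 | intermediate
28 | (2R,6S,7S,10R,11S,14S)-14-isopropenyl macrolactone phenol | CC1=CC[C@H](Br)[C@@]2(C)CC[C@@H](Br)[C@@](C)(O)CC[C@@H](C(C)=C)OC(=O)c3ccc(O)c(c3)C[C@H]12 | intermediate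
29 | CNP0215732.1 | CC1=CC[C@H](Br)[C@@]2(C)CC[C@@H](Br)[C@@](C)(O)CC[C@@H](C(C)(C)Br)OC(=O)c3ccc(O)c(c3)C[C@H]12 | target

Total step count: 17.
Longest linear sequence: 13 steps (5 to 8 to 10 to 12 to 13 to 15 to 17 to 18 to 23 to 24 to 26 to 27 to 28 to 29; steps 4–10 and 12–17).

The three steps most likely to fail are steps 10, 12 and 15.

The cyclisation of step 10 has no direct precedent: the neutral lactone 17 may ionise too slowly, or return to itself faster than the alkene captures the bromonium ion. The fallback sets out from 17 and activates it by O-alkylation instead of Lewis-acid complexation. Trimethyloxonium tetrafluoroborate and 2,6-di-tert-butyl-4-methylpyridine in CH2Cl2 give the O-methyl lactonium tetrafluoroborate F1, a dialkoxycarbenium ion whose tertiary C–O bond breaks without help and whose nucleofuge is a methyl ester that cannot fall back to the neutral lactone. The same bromonium-relay cyclisation then gives the cyclohexene methyl ester F2. SN2 demethylation with LiI in refluxing EtOAc, which spares the aryl pivalate and both C–Br bonds, comes back to the route at 18.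

The radical coupling of step 12 has to find the redox-active ester in the presence of a secondary alkyl bromide and an aryl bromide, and must take a trisubstituted alkenylzinc. The fallback sets out from 18 and makes the C9–C10 bond by a polar palladium coupling. Ester 20 is made as before and irradiated with LiI and catalytic PPh3 (blue light, acetone) to give the primary iodide F3 by iododecarboxylation. Zinc dust with LiCl in THF inserts only into the primary C–I bond to give the alkylzinc iodide F4. Negishi coupling with 19 under Pd(PPh3)4, where zerovalent palladium selects the alkenyl iodide over the aryl bromide, comes back at 23.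

The carbonylative ring closure of step 15 needs heat and an amine base on a substrate that carries a bromohydrin, and it must beat oligomerisation. The fallback sets out from 23 and separates carboxylation from ring closure. The aryl bromide is hydroxycarbonylated while no base-sensitive group is present (Pd(OAc)2, Xantphos, CO, H2O, Et3N, dioxane, 80 °C) to give the benzoic acid F5. ent-Shi epoxidation gives the epoxy acid F6. Li2NiBr4 and then HF·pyridine give, through the silylated bromohydrin F7, the seco acid F8. Shiina macrolactonisation (2-methyl-6-nitrobenzoic anhydride, DMAP, CH2Cl2, rt, slow addition) closes the lactone at the C14 hydroxyl and comes back at 27.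

Further compounds
F1 | step 10 | O-methyl lactonium tetrafluoroborate of 17 | C[O+]=C1CC[C@@](C)(O1)[C@@H](Br)CC/C(C)=C/Cc2cc(Br)ccc2OC(=O)C(C)(C)C.F[B-](F)(F)F
F2 | step 10 | methyl 3-[(1S,2R,6S)-6-bromo-2-{[5-bromo-2-(pivaloyloxy)phenyl]methyl}-1,3-dimethylcyclohex-3-en-1-yl]propanoate | CC1=CC[C@H](Br)[C@@](C)(CCC(=O)OC)[C@@H]1Cc2cc(Br)ccc2OC(=O)C(C)(C)C
F3 | step 12 | 4-bromo-2-{[(1R,5S,6S)-5-bromo-6-(2-iodoethyl)-2,6-dimethylcyclohex-2-en-1-yl]methyl}phenyl pivalate | CC1=CC[C@H](Br)[C@@](C)(CCI)[C@@H]1Cc2cc(Br)ccc2OC(=O)C(C)(C)C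
F4 | step 12 | alkylzinc iodide from F3 | CC1=CC[C@H](Br)[C@@](C)(CC[Zn]I)[C@@H]1Cc2cc(Br)ccc2OC(=O)C(C)(C)C
F5 | step 15 | benzoic acid from 23 (CO2H in place of the aryl Br) | CC1=CC[C@H](Br)[C@@](C)(CC/C=C(C)/CC[C@H](O[Si](CC)(CC)CC)C(C)=C)[C@@H]1Cc2cc(ccc2OC(=O)C(C)(C)C)C(=O)O
F6 | step 15 | (10S,11S)-epoxy benzoic acid | CC1=CC[C@H](Br)[C@@](C)(CC[C@@H]3O[C@@]3(C)CC[C@H](O[Si](CC)(CC)CC)C(C)=C)[C@@H]1Cc2cc(ccc2OC(=O)C(C)(C)C)C(=O)O
F7 | step 15 | (10R,11S)-bromohydrin 14-O-triethylsilyl benzoic acid | CC1=CC[C@H](Br)[C@@](C)(CC[C@@H](Br)[C@@](C)(O)CC[C@H](O[Si](CC)(CC)CC)C(C)=C)[C@@H]1Cc2cc(ccc2OC(=O)C(C)(C)C)C(=O)O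
F8 | step 15 | seco acid (10R,11S,14S) | CC1=CC[C@H](Br)[C@@](C)(CC[C@@H](Br)[C@@](C)(O)CC[C@H](O)C(C)=C)[C@@H]1Cc2cc(ccc2OC(=O)C(C)(C)C)C(=O)O
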